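Ring A of the target (O–C7–C8–C8'–C9') contains two neighbouring oxygen-bearing carbons, the benzylic ether carbon C7 and the tertiary carbinol C8, and C8 is at the same time the α-carbon of ring B (O–C7'–C8'–C8–C9). Both C–O bonds are traced back to a single oxygen atom laid across a C7=C8 arylidene bond on a ring B lactone. In one operation a dioxirane oxygenates this alkene on the face away from the C8' hydroxymethyl arm, and acid lets the C9' hydroxyl displace the oxirane oxygen at C7, which closes ring A and fixes C7 and C8. The precursor is an (E)-arylidene trans-lactone with a free C9' hydroxyl and a pivaloylated guaiacyl ring.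

Key step: step 10

Remark on the chemistry: lignan numbering is used (C7–C9 on the guaiacyl side, C7'–C9' on the veratryl side); the descriptor at C8' changes from S (acid 10) to R (alcohol 11) and that at C8 from R (lactone 18) to S (target 20) only through priority changes; an aryl pivalate does not outlast i-Bu2AlH, so its removal is planned into the lactone reduction (step 11).

Step 1
Reactants: 1 vanillin
Product: 2 4-formyl-2-methoxyphenyl pivalate
Conditions: PivCl, Et3N, DMAP (cat.), CH2Cl2, 0 °C → rt
Reagents that add atoms: pivaloyl chloride, CC(C)(C)C(=O)Cl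
Why: DMAP-catalysed O-acylation of a phenol by an acid chloride is routine, and the hindered, electron-withdrawing pivalate should later resist enolate chemistry and temper the guaiacyl ring.

Step 2
Reactants: 3 (S)-4-benzyl-1,3-oxazolidin-2-one; 4 methyl 4-chloro-4-oxobutanoate
Product: 5 methyl 4-[(4S)-4-benzyl-2-oxo-1,3-oxazolidin-3-yl]-4-oxobutanoate
Conditions: n-BuLi, THF, −78 °C; then 4, −78 → 0 °C
Reagents that add atoms: none
Why: N-acylation of the lithiated Evans oxazolidinone by an acid chloride is fast at −78 °C and leaves the methyl ester untouched, giving the succinate imide that carries C9', C8', C8 and C9.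

Step 3
Reactants: 5 succinate imide; 6 3,4-dimethoxybenzaldehyde
Product: 8 (4S)-4-benzyl-3-{[(2S,3S)-2-(3,4-dimethoxyphenyl)-5-oxotetrahydrofuran-3-yl]carbonyl}-1,3-oxazolidin-2-one (trans-lactone imide), via syn-aldol adduct 7 (not isolated)
Conditions: Bu2BOTf, i-Pr2NEt, CH2Cl2, 0 °C; then 6, −78 → 0 °C; H2O2, pH 7 buffer, MeOH, 0 °C; then PPTS (cat.), CH2Cl2, rt
Reagents that add atoms: none
Why: In this Evans syn-aldol reaction the Z-boron enolate of the imide (the ester is not enolised) adds through a Zimmerman–Traxler chair on the face away from the benzyl group, which sets C8' and C7' as the (3S,4S) syn pair of 7, and the γ-hydroxy ester then lactonises with loss of methanol to the trans-lactone.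

Step 4
Reactants: 8 trans-lactone imide
Product: 10 (2S,3S)-2-(3,4-dimethoxyphenyl)-5-oxotetrahydrofuran-3-carboxylic acid, via peroxy acid 9 (not isolated)
Conditions: LiOH, H2O2, THF/H2O (3:1), 0 °C; aq. Na2SO3; then 1 M HCl to pH 2
Reagents that add atoms: hydrogen peroxide, OO
Why: Hydroperoxide cleavage of the Evans imide attacks the exocyclic carbonyl selectively, sulfite reduces the peroxy acid, and acidification re-closes any opened lactone, so the trans arrangement should be kept and the auxiliary recovered.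

Step 5
Reactants: 10 paraconic acid
Product: 11 (4R,5S)-5-(3,4-dimethoxyphenyl)-4-(hydroxymethyl)dihydrofuran-2(3H)-one
Conditions: BH3·SMe2, THF, 0 °C → rt; MeOH quench
Reagents that add atoms: none
Why: Chemoselective borane reduction takes a carboxylic acid (through its acyloxyborane) to the primary alcohol much faster than it touches a γ-lactone, so C9' should reach the alcohol level with ring B and both stereocentres intact.

Step 6
Reactants: 11 hydroxymethyl lactone
Product: 12 (4R,5S)-4-({[tert-butyl(dimethyl)silyl]oxy}methyl)-5-(3,4-dimethoxyphenyl)dihydrofuran-2(3H)-one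
Conditions: TBSCl, imidazole, DMF, rt
Reagents that add atoms: tert-butyldimethylsilyl chloride, CC(C)(C)[Si](C)(C)Cl
Why: Standard silylation of a primary alcohol masks the C9' hydroxyl for the enolate and sulfonylation steps that follow.

Step 7
Reactants: 12 silyl ether lactone; 2 4-formyl-2-methoxyphenyl pivalate
Product: 13 4-{hydroxy[(3R,4R,5S)-4-({[tert-butyl(dimethyl)silyl]oxy}methyl)-5-(3,4-dimethoxyphenyl)-2-oxotetrahydrofuran-3-yl]methyl}-2-methoxyphenyl pivalate (both C7 carbinol epimers)
Conditions: LiN(i-Pr)2, THF, −78 °C; then 2, −78 °C; aq. NH4Cl at −78 °C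
Reagents that add atoms: none
Why: Directed aldol addition of the lithium lactone enolate to the aldehyde at −78 °C should occur anti to the C8' substituent without attack on the hindered pivalate, and the carbinol epimers do not matter because C7 becomes trigonal in the next step.

Step 8
Reactants: 13 aldol adduct
Product: 15 4-{(E)-[(4R,5S)-4-({[tert-butyl(dimethyl)silyl]oxy}methyl)-5-(3,4-dimethoxyphenyl)-2-oxodihydrofuran-3(2H)-ylidene]methyl}-2-methoxyphenyl pivalate, via benzylic mesylate 14 (not isolated)
Conditions: MsCl, Et3N, CH2Cl2, 0 °C; then DBU, 0 °C → rt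
Reagents that add atoms: none
Why: Mesylation followed by E1cB elimination completes the aldol condensation, and both carbinol epimers should converge on the thermodynamically preferred (E)-arylidene lactone with the aryl group turned away from the carbonyl.

Step 9
Reactants: 15 (E)-arylidene silyl ether
Product: 16 4-{(E)-[(4R,5S)-5-(3,4-dimethoxyphenyl)-4-(hydroxymethyl)-2-oxodihydrofuran-3(2H)-ylidene]methyl}-2-methoxyphenyl pivalate
Conditions: HF·pyridine, pyridine, THF, 0 °C → rt
Reagents that add atoms: none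
Why: Buffered fluoride desilylation removes the primary silyl ether under weakly acidic conditions that spare the aryl pivalate (which basic fluoride would cleave) and the conjugated lactone.

Step 10
Reactants: 16 (E)-arylidene hydroxymethyl lactone
Product: 18 4-[(1R,2R,5R,6S)-6-(3,4-dimethoxyphenyl)-1-hydroxy-8-oxo-3,7-dioxabicyclo[3.3.0]octan-2-yl]-2-methoxyphenyl pivalate, via spiro-epoxide 17 (not isolated)
Conditions: dimethyldioxirane (acetone solution, 3 equiv), CH2Cl2, 0 °C → rt, dark; evaporate; then camphorsulfonic acid (0.2 equiv), CH2Cl2, 0 °C → rt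
Reagents that add atoms: dimethyldioxirane, CC1(C)OO1
Why: Dimethyldioxirane transfers one oxygen atom to C7=C8 in a concerted spiro transition state, so the (E) geometry passes unchanged into oxirane 17, and camphorsulfonic acid then activates the oxirane for attack of the C9' hydroxyl on benzylic C7 from the side opposite the oxirane oxygen, which forms the C7–O bond of ring A with inversion and leaves the former oxirane oxygen on C8 as the tertiary hydroxyl. The closest known reaction types are the dioxirane epoxidation of α-alkylidene lactones and cinnamates and the acid-mediated cyclisation of aryl-substituted 3,4-epoxy alcohols to tetrahydrofuran-3-ols. Ring A closes in the 5-endo epoxide-opening mode (both oxirane carbons end up in the new five-membered ring), the alternative 4-exo attack at C8 being disfavoured by ring strain and by the lactone carbonyl on C8. C8 is controlled by the face of oxygen transfer: allylic 1,3-strain with the (E)-aryl group turns the C8' hydroxymethyl arm perpendicular to the alkene plane, so the oxidant approaches from the opposite face and the ring fusion is necessarily cis. C7 is controlled by the alkene geometry together with the invertive opening, which places the guaiacyl group exo. The step needs an SN2-like rather than a carbocationic opening and oxidation of the alkene only; the electron-withdrawing pivalate keeps the guaiacyl ring from stabilising a free C7 cation, and the C9' hydroxyl is set free only one step earlier so that it meets the oxidant briefly at 0 °C.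

Step 11
Reactants: 18 8-hydroxy furofuranone pivalate
Product: 19 (1R,2R,5R,6S)-6-(3,4-dimethoxyphenyl)-2-(4-hydroxy-3-methoxyphenyl)-3,7-dioxabicyclo[3.3.0]octane-1,8-diol (lactol; both C9 anomers)
Conditions: i-Bu2AlH (5 equiv), CH2Cl2, −78 °C; MeOH, then aq. KNaC4H4O6 (potassium sodium tartrate)
Reagents that add atoms: none
Why: Partial reduction of a γ-lactone by i-Bu2AlH at −78 °C should stop at the aluminium hemiacetal, and the excess reagent cleaves the aryl pivalate reductively in the same flask, so the lactol and the free phenol arise together without touching any stereocentre of the bicycle.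

Step 12
Reactants: 19 lactol
Product: 20 (1S,2R,5R,6S)-6-(3,4-dimethoxyphenyl)-2-(4-hydroxy-3-methoxyphenyl)-3,7-dioxabicyclo[3.3.0]octan-1-ol (target)
Conditions: Et3SiH (5 equiv), BF3·OEt2 (2 equiv), CH2Cl2, −78 → −40 °C; aq. NaHCO3
Reagents that add atoms: none
Why: In this ionic hydrogenation BF3·OEt2 ionises the anomeric hydroxyl to the ring B oxocarbenium ion, which Et3SiH should reduce to the C9 methylene at low temperature before the benzylic C7–O and C7'–O bonds can ionise.

Compound list
1 | vanillin | COc1cc(C=O)ccc1O | starting material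
2 | 4-formyl-2-methoxyphenyl pivalate | COc1cc(C=O)ccc1OC(=O)C(C)(C)C | intermediate
3 | (S)-4-benzyl-1,3-oxazolidin-2-one | O=C1N[C@@H](Cc2ccccc2)CO1 | starting material
4 | methyl 4-chloro-4-oxobutanoate | COC(=O)CCC(=O)Cl | starting material
5 | methyl 4-[(4S)-4-benzyl-2-oxo-1,3-oxazolidin-3-yl]-4-oxobutanoate | COC(=O)CCC(=O)N1[C@@H](Cc2ccccc2)COC1=O | intermediate
6 | 3,4-dimethoxybenzaldehyde | COc1ccc(C=O)cc1OC | starting material
7 | methyl (3S,4S)-3-{[(4S)-4-benzyl-2-oxo-1,3-oxazolidin-3-yl]carbonyl}-4-(3,4-dimethoxyphenyl)-4-hydroxybutanoate (syn-aldol adduct, not isolated) | COC(=O)C[C@H](C(=O)N1[C@@H](Cc2ccccc2)COC1=O)[C@H](O)c1ccc(OC)c(OC)c1 | intermediate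
8 | (4S)-4-benzyl-3-{[(2S,3S)-2-(3,4-dimethoxyphenyl)-5-oxotetrahydrofuran-3-yl]carbonyl}-1,3-oxazolidin-2-one | O=C1C[C@H](C(=O)N2[C@@H](Cc3ccccc3)COC2=O)[C@@H](c2ccc(OC)c(OC)c2)O1 | intermediate
9 | (2S,3S)-2-(3,4-dimethoxyphenyl)-5-oxotetrahydrofuran-3-carboperoxoic acid (peroxy acid, not isolated) | O=C1C[C@H](C(=O)OO)[C@@H](c2ccc(OC)c(OC)c2)O1 | intermediate
10 | (2S,3S)-2-(3,4-dimethoxyphenyl)-5-oxotetrahydrofuran-3-carboxylic acid | O=C1C[C@H](C(=O)O)[C@@H](c2ccc(OC)c(OC)c2)O1 | intermediate
11 | (4R,5S)-5-(3,4-dimethoxyphenyl)-4-(hydroxymethyl)dihydrofuran-2(3H)-one | O=C1C[C@H](CO)[C@@H](c2ccc(OC)c(OC)c2)O1 | intermediate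
12 | (4R,5S)-4-({[tert-butyl(dimethyl)silyl]oxy}methyl)-5-(3,4-dimethoxyphenyl)dihydrofuran-2(3H)-one | O=C1C[C@H](CO[Si](C)(C)C(C)(C)C)[C@@H](c2ccc(OC)c(OC)c2)O1 | intermediate
13 | 4-{hydroxy[(3R,4R,5S)-4-({[tert-butyl(dimethyl)silyl]oxy}methyl)-5-(3,4-dimethoxyphenyl)-2-oxotetrahydrofuran-3-yl]methyl}-2-methoxyphenyl pivalate (both C7 epimers) | O=C1[C@@H](C(O)c2ccc(OC(=O)C(C)(C)C)c(OC)c2)[C@H](CO[Si](C)(C)C(C)(C)C)[C@@H](c2ccc(OC)c(OC)c2)O1 | intermediate
14 | C7 methanesulfonate of 13 (benzylic mesylate, not isolated) | O=C1[C@@H](C(OS(C)(=O)=O)c2ccc(OC(=O)C(C)(C)C)c(OC)c2)[C@H](CO[Si](C)(C)C(C)(C)C)[C@@H](c2ccc(OC)c(OC)c2)O1 | intermediate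
15 | 4-{(E)-[(4R,5S)-4-({[tert-butyl(dimethyl)silyl]oxy}methyl)-5-(3,4-dimethoxyphenyl)-2-oxodihydrofuran-3(2H)-ylidene]methyl}-2-methoxyphenyl pivalate | COc1cc(/C=C2\[C@H](CO[Si](C)(C)C(C)(C)C)[C@@H](c3ccc(OC)c(OC)c3)OC2=O)ccc1OC(=O)C(C)(C)C | intermediate
16 | 4-{(E)-[(4R,5S)-5-(3,4-dimethoxyphenyl)-4-(hydroxymethyl)-2-oxodihydrofuran-3(2H)-ylidene]methyl}-2-methoxyphenyl pivalate | COc1cc(/C=C2\[C@H](CO)[C@@H](c3ccc(OC)c(OC)c3)OC2=O)ccc1OC(=O)C(C)(C)C | intermediate
17 | 4-[(2S,3R,6S,7R)-6-(3,4-dimethoxyphenyl)-7-(hydroxymethyl)-4-oxo-1,5-dioxaspiro[2.4]heptan-2-yl]-2-methoxyphenyl pivalate (spiro-epoxide, oxirane oxygen anti to the hydroxymethyl group, not isolated) | COc1cc([C@@H]2O[C@@]23C(=O)O[C@H](c4ccc(OC)c(OC)c4)[C@H]3CO)ccc1OC(=O)C(C)(C)C | intermediate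
18 | 4-[(1R,2R,5R,6S)-6-(3,4-dimethoxyphenyl)-1-hydroxy-8-oxo-3,7-dioxabicyclo[3.3.0]octan-2-yl]-2-methoxyphenyl pivalate | COc1cc([C@H]2OC[C@@H]3[C@@H](c4ccc(OC)c(OC)c4)OC(=O)[C@]23O)ccc1OC(=O)C(C)(C)C | intermediate
19 | (1R,2R,5R,6S)-6-(3,4-dimethoxyphenyl)-2-(4-hydroxy-3-methoxyphenyl)-3,7-dioxabicyclo[3.3.0]octane-1,8-diol (both anomers) | COc1cc([C@H]2OC[C@@H]3[C@@H](c4ccc(OC)c(OC)c4)OC(O)[C@]23O)ccc1O | intermediate
20 | (1S,2R,5R,6S)-6-(3,4-dimethoxyphenyl)-2-(4-hydroxy-3-methoxyphenyl)-3,7-dioxabicyclo[3.3.0]octan-1-ol | COc1cc([C@H]2OC[C@@H]3[C@@H](c4ccc(OC)c(OC)c4)OC[C@]23O)ccc1O | target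

Total step count: 12. Longest linear sequence: 11 (steps 2–12; step 1 is a one-step branch that joins at step 7).

Steps most likely to fail

Step 10. Oxygen transfer to the electron-poor alkene may be slow enough for oxidation of the veratryl ring or the primary alcohol to compete. Face selectivity may erode if the free hydroxyl steers the oxidant, and ionisation at C7 ahead of ring closure would scramble that centre. The fallback sets out from silyl ether 15 and replaces the oxirane by a diol and a sulfonate. Dihydroxylation with OsO4 (cat.) and N-methylmorpholine N-oxide in acetone/water, anti to the silyloxymethyl arm, should give the syn-7,8-diol F1. MsCl and Et3N at −20 °C should sulfonylate only the secondary benzylic hydroxyl to give the benzylic mesylate F2. HF·pyridine then frees the C9' hydroxyl to give the hydroxy mesylate F3. Warming F3 with 2,6-lutidine in MeCN closes ring A by 5-exo-tet displacement with inversion at C7, and the route is rejoined at 18.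

Step 12. The Lewis acid may ionise the benzylic C7–O or C7'–O bonds, leading to epimerisation or reductive ring opening instead of clean loss of the anomeric oxygen. The fallback sets out from lactone 18 and avoids Lewis acid altogether. LiAlH4 in THF reduces the lactone and strips the pivalate to give the ring-B-opened tetraol F4. TsCl (2.2 equiv) in pyridine sulfonylates the phenol and the primary C9 hydroxyl to give the bis-tosylate F5. On warming, the C7' hydroxyl displaces the C9 tosylate (5-exo-tet, C7' untouched) to give the aryl tosylate F6. KOH in aqueous MeOH at 60 °C then frees the phenol, and the route is rejoined at 20.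

Step 8. The elimination may give incomplete (E) selectivity, or the base may move the double bond into ring B. The fallback sets out from lactone 12 and builds the alkene by olefination. LiN(i-Pr)2 (2.2 equiv) and ClP(O)(OEt)2 in THF (enol phosphate, then 1,3-shift of phosphorus to carbon) should give the α-phosphono lactone F7. A Horner–Wadsworth–Emmons reaction of F7 with aldehyde 2 (LiCl, DBU, MeCN) should favour the (E)-arylidene, and the route is rejoined at 15.

Further compounds
F1 | step 10 | 4-{(S)-hydroxy[(3R,4R,5S)-4-({[tert-butyl(dimethyl)silyl]oxy}methyl)-5-(3,4-dimethoxyphenyl)-3-hydroxy-2-oxotetrahydrofuran-3-yl]methyl}-2-methoxyphenyl pivalate (syn-7,8-diol) | COc1cc([C@H](O)[C@@]2(O)C(=O)O[C@H](c3ccc(OC)c(OC)c3)[C@H]2CO[Si](C)(C)C(C)(C)C)ccc1OC(=O)C(C)(C)C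
F2 | step 10 | C7 methanesulfonate of F1 (benzylic mesylate) | COc1cc([C@H](OS(C)(=O)=O)[C@@]2(O)C(=O)O[C@H](c3ccc(OC)c(OC)c3)[C@H]2CO[Si](C)(C)C(C)(C)C)ccc1OC(=O)C(C)(C)C
F3 | step 10 | desilylated F2 (hydroxy mesylate with free C9' hydroxyl) | COc1cc([C@H](OS(C)(=O)=O)[C@@]2(O)C(=O)O[C@H](c3ccc(OC)c(OC)c3)[C@H]2CO)ccc1OC(=O)C(C)(C)C
F4 | step 12 | (2R,3S,4R)-4-[(S)-(3,4-dimethoxyphenyl)(hydroxy)methyl]-2-(4-hydroxy-3-methoxyphenyl)-3-(hydroxymethyl)tetrahydrofuran-3-ol (tetraol) | COc1cc([C@H]2OC[C@H]([C@H](O)c3ccc(OC)c(OC)c3)[C@]2(O)CO)ccc1O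
F5 | step 12 | bis(4-methylbenzenesulfonate) of F4 at the phenol and the primary C9 hydroxyl | COc1cc([C@H]2OC[C@H]([C@H](O)c3ccc(OC)c(OC)c3)[C@]2(O)COS(=O)(=O)c2ccc(C)cc2)ccc1OS(=O)(=O)c1ccc(C)cc1
F6 | step 12 | 4-[(1S,2R,5R,6S)-6-(3,4-dimethoxyphenyl)-1-hydroxy-3,7-dioxabicyclo[3.3.0]octan-2-yl]-2-methoxyphenyl 4-methylbenzenesulfonate | COc1cc([C@H]2OC[C@@H]3[C@@H](c4ccc(OC)c(OC)c4)OC[C@]23O)ccc1OS(=O)(=O)c1ccc(C)cc1
F7 | step 8 | diethyl [(3S,4R,5S)-4-({[tert-butyl(dimethyl)silyl]oxy}methyl)-5-(3,4-dimethoxyphenyl)-2-oxotetrahydrofuran-3-yl]phosphonate | O=C1[C@@H](P(=O)(OCC)OCC)[C@H](CO[Si](C)(C)C(C)(C)C)[C@@H](c2ccc(OC)c(OC)c2)O1
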